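The constants of the chain steps are hidden, so we read one lumped constant off the earlier runs.

all flasks: initiator 10 mM

|  | starting material | partner | protic impurity | temperature | remark | time |
|---|---|---|---|---|---|---|
| gamma | 0.10 M | 0.50 M | 3.2 mM | −35 °C | run made earlier |  |
| eta | 0.10 M | 0.50 M | 3.8 mM | −20 °C | run made earlier |  |
| epsilon | 0.16 M | 0.50 M | 5 mM | −35 °C | run made earlier |  |
| red | 0.15 M | 0.500 M | 3.00 mM | −20 °C |  | 3.0 h |
| amber | 0.10 M | 0.500 M | 5.00 mM | −20 °C |  | 3.0 h |

gamma run (percent of the starting material charged)

| time / h | product / % |
|---|---|
| 0.417 | 0.5 |
| 1.00 | 2.5 |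
| 2.00 | 0.5 |
| 3.00 | 3.8 |
| 4.00 | 6.4 |

eta run (percent of the starting material charged)

| time / min | product / % |
|---|---|
| 25.0 | 5.4 |
| 50.0 | 10.7 |
| 80.0 | 13.8 |
| 90.0 | 13.6 |
| 120 | 18.4 |

epsilon run (percent of the starting material charged)

| time / h | product / % |
|---|---|
| 0.417 | 2.3 |
| 1.00 | 2.1 |
| 2.00 | 2.7 |
| 3.00 | 2.4 |
| 4.00 | 5.2 |

(scatter of a reading: 1 percentage point)

- which one finishes higher in amount of product, in percent of the starting material charged ("neither" within 2 percentage points) (red / amber / neither)
- amount of product at the end, in percent of the starting material charged, red
- amount of product at the end, in percent of the starting material charged, amber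

- reactions considered so far: 2 second chain carrier -> ended chains; partner + first chain carrier <-> product + second chain carrier; starting material + protic impurity -> quenched substrate; initiator -> 2 initiating radical; starting material + initiating radical -> capped initiator + first chain carrier; starting material + second chain carrier -> by-product + first chain carrier; 2 partner -> homo dimer

As in a radical chain polymerisation, we take the second chain carrier to be at steady state, made through the initiator and ended in pairs. For a fixed initiator charge and temperature, and while partner is present, we then expect c(second chain carrier) to stand at one level whatever c(starting material) is, and the starting material to fall pseudo-first-order. The gamma and epsilon runs do not speak against this: they share a temperature but differ in starting material, 0.10 M against 0.16 M, and in protic impurity, 3.2 mM against 5 mM, and their last readings are 6.4% and 5.2%, with a scatter of 1 percentage point.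

We also take the protic impurity to remove its own amount of starting material at the outset, which leaves the eta run a free share of 96.2%. What we carry is the chain constant, the fraction of free starting material turned to product per hour at fixed initiator and temperature.

We get it in two ways from the eta run, which has the temperature and initiator of red and amber. Its last reading, at 120 min, gives 0.106 h⁻¹. Its reading at 50.0 min gives 0.141 h⁻¹, which is higher. The two part, so at least one of them is off. Against the curve of 0.106 h⁻¹, the early reading stands 2.6 points high, yet the reading at 90.0 min gives 0.102 h⁻¹, close to the last one. We therefore treat the early value as scatter on a small conversion and keep 0.106 h⁻¹.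

Over 3.0 h, with free shares of 98.0% and 95.0%, our reckoning gives 26.7% for red and 25.9% for amber. The gap of 0.80 points is smaller than the margin, so we say neither.

The forecast also says neither, but with lower figures, 24.5% for red and 23.5% for amber, holding that “percent conversion should barely depend on its concentration”.

The flask gives neither: 27.7% for red and 27.1% for amber.

    2 second chain carrier → ended chains (k = 3.00 × 10⁶ M⁻¹ s⁻¹, Ea = 20.0 kJ mol⁻¹)
    partner + first chain carrier ⇌ product + second chain carrier (K = 0.400, k = 2.10 × 10⁵ M⁻¹ h⁻¹, Ea = 38.0 kJ mol⁻¹, ΔH = −39.0 kJ mol⁻¹)
    starting material + protic impurity → quenched substrate (k = 330 M⁻¹ h⁻¹, Ea = 52.0 kJ mol⁻¹)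
    initiator → 2 initiating radical (k = 0.0130 h⁻¹, Ea = 89.0 kJ mol⁻¹)
    starting material + initiating radical → capped initiator + first chain carrier (k = 15000 M⁻¹ s⁻¹, Ea = 20.0 kJ mol⁻¹)
    starting material + second chain carrier → by-product + first chain carrier (k = 1.00 × 10⁶ M⁻¹ h⁻¹, Ea = 40.0 kJ mol⁻¹)
    2 partner → homo dimer (k = 0.680 M⁻¹ h⁻¹, Ea = 51.0 kJ mol⁻¹)
    (constants at −20 °C)

Amber's result, read the same way, gives 0.112 h⁻¹, beside the carried 0.106 h⁻¹. Now take a flask like amber but with 0.017 M of initiator. With carriers ending in pairs, we reckon the carrier level to go as the root of the initiator charge, a factor 1.30, so the constant becomes 0.138 h⁻¹ and the product 32.2%. At 3.00 h, c(second chain carrier) in that flask stands 1.30 times amber's. That flask gives 34.0% of product, with 61.0% of the starting material left.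

Readings and results were generated by integration with constants of no real substance; scatter was added.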